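I had no constants for this chemistry, just two earlier runs and a decision to take: whether alpha, at 2.40 equivalents of reagent, may stand its full 6.0 min if I want the isomer of the product to be what it holds most of.

all flasks: starting material 0.50 M
- autumn: reagent 0.59 M; run made earlier
- noon: reagent 1.9 M; run made earlier
- alpha: reagent 1.20 M; time 6.0 min
- zeta: reagent 0.400 M; time 6.0 min

| run | time / min | bis adduct / % | isomer of the product / % | starting material / % | tris adduct / % | first product / % |
|---|---|---|---|---|---|---|
| autumn | 0.250 | 4 | 6 | 44 | 0 | 43 |
| autumn | 0.833 | 11 | 14 | 25 | 3 | 45 |
| autumn | 1.33 | 9 | 18 | 22 | 0 | 45 |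
| autumn | 2.00 | 11 | 19 | 21 | 2 | 45 |
| autumn | 3.00 | 12 | 19 | 20 | 1 | 44 |
| noon | 0.250 | 26 | 25 | 7 | 14 | 33 |
| noon | 0.833 | 20 | 34 | 0 | 44 | 5 |
| noon | 1.33 | 14 | 24 | 0 | 59 | 1 |
| noon | 2.00 | 10 | 17 | 0 | 73 | 4 |
| noon | 3.00 | 7 | 11 | 1 | 83 | 0 |

(readings scatter by 1.5 percentage points)

* which of these there is most of at the end, counted by the starting material in it, alpha (first product / isomer of the product / tris adduct / bis adduct / starting material)
* which of these there is most of at the end, counted by the starting material in it, zeta (first product / isomer of the product / tris adduct / bis adduct / starting material)
* final amount of the leader among these, as a percentage of the starting material charged, in alpha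
* final amount of the leader among these, as a percentage of the starting material charged, in zeta



In the noon run, isomer and bis adduct fell together: 34% against 20% at 0.833 min, and 11% against 7% at 3.00 min. So I treated their exchange as a fast pre-equilibrium and counted the two as one pool. Summed from 0.833 min on, bis adduct made up 37.2% of the noon pool, and I called this the free share.

With the isomer counted as carrying two reagent units, the last autumn reading adds up to 1.09 equivalents of the 1.18 charged. I kept that count for alpha. At zero starting material, first product and reagent, the balance would leave alpha with 40.0% of its charge as tris adduct and a pool of 60.0%. Of that pool, 37.7% would be isomer, less than the tris adduct. The gap is narrow, but I committed to tris adduct for alpha, near 40.0%, and decided that a flask meant for isomer must be stopped earlier.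

The forecast named isomer of the product at 40% for alpha, saying “the remaining 0.4 equiv is consumed slowly”, and first product at 45% for zeta. On alpha's leader we differed.

    bis adduct ⇌ isomer of the product (K = 1.50, k = 0.170 /s)
    crystals ⇌ by-product, rate k2*(cs2 - [by-product]) while solid is left; crystals form when [by-product] > cs2 (solubility = 5.10 mM, k = 5.80 /s)
    starting material + reagent → first product + by-product (k = 0.140 /M/s)
    reagent + first product → bis adduct + by-product (k = 0.0850 /M/s)
    reagent + bis adduct → tris adduct + by-product (k = 0.0450 /M/s)

Alpha ended with tris adduct first at 41.0%, and zeta with first product first at 44.7%, its reagent at 0% of charge. Alpha read at 1.50 min still held 12.2% of its reagent and 12.9% first product. Alpha's pool of 60.4% at that time and the free share give 37.9% isomer; the flask held 36.2%, more than the tris adduct at 25.7%. After that, reagent went on adding to first product and bis adduct in alpha until, at 6.0 min, 1.4% of it remained, the pool of 54.7% held 34.4% isomer by the free share against 32.9% in the flask, and tris adduct stood at 41.0%.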